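At early times the solid substrate stands undissolved, and ring forms from what has dissolved.

    starting material → ring (k1 = 0.088 s⁻¹, Ea1 = 86.0 kJ mol⁻¹)
    starting material + starting material ⇌ open dimer (K2 = 7.2 M⁻¹, k2 = 1.2 M⁻¹ s⁻¹, Ea2 = 51.0 kJ mol⁻¹, ΔH2 = −59.0 kJ mol⁻¹)
    crystals ⇌ ring, rate k3*(cs3 - [ring]) while solid is left; crystals form when [ring] > cs3 (cs3 = 11 mM, k3 = 0.11 s⁻¹)
    ring → over-reaction product (k4 = 0.0032 s⁻¹, Ea4 = 95.0 kJ mol⁻¹)
    solid substrate ⇌ starting material, rate k5*(cs5 - [starting material]) while solid is left; crystals form when [starting material] > cs5 (cs5 = 23 mM, k5 = 0.044 s⁻¹)
    (constants at 25 °C)

in all of them: solid substrate 0.050 M; time 2.0 min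

| run | temperature |
|---|---|
| Wednesday's | 45 °C |
| Thursday's | −15 °C |
| Tuesday's | 25 °C |
| Friday's | 5 °C |

- a species is counted by the solid substrate in it: one open dimer counts as two
- amounts and yields of ring count crystals too
- a doubled species enters its step squared and goes two at a time
- given per volume of solution although it is solid: crystals, solid substrate
- at 25 °C the constants are as listed, elsewhere as the activation energies and enthalpies make them
- at the start none of the solid substrate is in solution
- what has only dissolved of solid substrate counts as not reacted

1. the best flask by amount of ring, in percent of the solid substrate charged; "all alike" if 1.5 percentage points covers them all (Wednesday's / Thursday's / Tuesday's / Friday's / all alike)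
2. amount of ring at the end, in percent of the solid substrate charged, Wednesday's
3. amount of ring at the end, in percent of the solid substrate charged, Thursday's
4. amount of ring at the end, in percent of the solid substrate charged, Tuesday's
5. amount of ring at the end, in percent of the solid substrate charged, Friday's

Take Tuesday's flask, at 25 °C, where the constants stand as listed, and turn them into times at the charge. You lose starting material to cyclisation with a life of 11.4 s, so while solid is left I reckon it levels off in solution at 7.67 mM, where feed and use balance. At that level the solid feeds 0.675 mM s⁻¹, and the feed time t_f, the charge over that rate, is 1.24 min. That is longer than the life of starting material, so in Tuesday's flask I take dissolving as the rate-limiting step of making ring. The open dimer adds no third time: it falls back in 6.00 s, far inside t_f, and at that level it holds 1.69% of the charge.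

The second time belongs to the crystals. While they stand with the solution near the ring's solubility, over-reaction runs at a constant 0.0352 mM s⁻¹, zero-order in the amount of crystals. The wear time t_w, the charge over that rate, 23.7 min, is the second clock. The charge cancels from the ratio t_w/t_f, here 19.1. In Tuesday's flask your run of 2.0 min lies beyond t_f and well short of t_w. Charging wear over the whole run costs 8.44%, so I commit to ring near 91.6% in Tuesday's flask. Over-reaction speeds up 4200 times from the flask at −15 °C to the one at 45 °C, so t_w shortens on the hot side. I have reckoned neither cold flask, so my pick of Tuesday's flask is a judgement and not a result of these two times.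

The forecast names Tuesday's, with 90% there, 16% in Wednesday's, 1.7% in Thursday's and 26% in Friday's, on the ground that “crystallised ring is shielded from over-reaction”.

The simulation puts Tuesday's ahead with 90.3% of ring and 9.41% of over-reaction product, against 13.6% in Wednesday's, 1.75% in Thursday's and 25.9% in Friday's.

Tuesday's flask has not come to rest at 2.00 min. Its crystals stand at 68.3% of the charge, and I reckon that fraction of t_w clears them in a further 16.2 min. The ring held dissolved at its solubility is 22.0% of the charge. Letting it decay with a life of 5.21 min for the remaining 1.84 min reckons to 15.5%. At 20.0 min Tuesday's flask holds crystals 0%, over-reaction product 82.8% and ring 17.2%.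

All constants are made up; the rest is arithmetic.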